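Each outer ring A is counted from its CH2-bearing carbon: carbon 1 (C–CH2), carbon 2 (C–Br), carbon 3 (C–Br), carbon 4 (C–OH), carbon 5 (C–OH), carbon 6 (C–H); ring B is the central ring.
Retrosynthesis cuts, in order: the three O–CH3 bonds on ring B, the three late C–Br bonds (ring B and carbon 3 of both rings A), the C–O bond at carbon 4 of both rings A, and last the two CH2–ring B bonds.
Enabling feature: the carbon-4 oxygen of ring A is ortho to the carbon-5 oxygen, and in a 2-bromo-5-hydroxybenzyl arm carbon 4 is the only unhindered ortho carbon of that phenol, since carbon 6 sits between the OH and the benzylic carbon and the para carbon 2 already carries Br; a phenol-to-catechol oxygenation can therefore be aimed at carbon 4 on both arms at once.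
Forward: aldehyde reduction, twofold Friedel–Crafts benzylation joining two ring A units to ring B, two-directional IBX oxygenation with in-flask reduction, threefold bromination, ether cleavage; all three rings are bought, none is built.
Stereochemistry: the target has no stereocentre and no double-bond geometry, so nothing has to be set.

Key step: step 3

**Route**

Step 1
Reactants: 1 2-bromo-5-hydroxybenzaldehyde
Product: 2 4-bromo-3-(hydroxymethyl)phenol (2-bromo-5-hydroxybenzyl alcohol)
Conditions: NaBH4, MeOH, 0 °C to rt; then H2O
Reagents that add atoms: none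
Why: Borohydride reduction of an aryl aldehyde to the benzylic alcohol is fast and chemoselective, leaving the aryl bromide and the phenol untouched.

Step 2
Reactants: 2 4-bromo-3-(hydroxymethyl)phenol (2.1 equiv); 3 1,3,5-trimethoxybenzene (1.0 equiv)
Product: 4 2,4-bis(2-bromo-5-hydroxybenzyl)-1,3,5-trimethoxybenzene
Conditions: TfOH (10 mol %), 1,1,1,3,3,3-hexafluoropropan-2-ol (HFIP), 50 °C
Reagents that add atoms: none
Why: This is a twofold Brønsted-acid-catalysed dehydrative Friedel–Crafts benzylation, in which TfOH in the strongly ionising HFIP medium should activate even a benzylic alcohol without a cation-stabilising group, the triether 3 is far more nucleophilic than the bromophenol ring of 2 so self-condensation should not compete, and the third site of ring B is slowed by two flanking methoxy groups that are each buttressed by a new benzyl group.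

Step 3
Reactants: 4 2,4-bis(2-bromo-5-hydroxybenzyl)-1,3,5-trimethoxybenzene
Product: 6 2,4-bis(2-bromo-4,5-dihydroxybenzyl)-1,3,5-trimethoxybenzene, via bis(ortho-quinone) 5 (not isolated)
Conditions: IBX (2.2 equiv), DMF, 23 °C, dark; then Na2S2O4, H2O, 0 °C, same flask
Reagents that add atoms: IBX (2-iodoxybenzoic acid), OI1(=O)OC(=O)c2ccccc12
Why: Each carbon-5 hydroxyl of ring A should exchange onto the pentavalent iodine of IBX to give an aryloxy iodane that hands an iodine-bound oxygen to the neighbouring ring carbon through a cyclic, sigmatropic-type transition state, after which the trivalent-iodine catechol adduct collapses to the ortho-quinone and 2-iodobenzoic acid, and Na2S2O4 then returns both quinone units of 5 to catechols. The closest known reaction type is the IBX ortho-oxygenation (oxidative dearomatisation) of alkyl-substituted phenols to ortho-quinones with reductive work-up, run here in both directions at once on two identical, electronically insulated arms. No ring closes and no stereocentre arises; the step makes only the two C–O bonds at carbon 4 of the two rings A. The selectivity it needs is carbon 4 over carbon 6 on each ring, and the substrate secures it because carbon 6 is wedged between the hydroxyl and the benzylic carbon carrying the di-ortho-methoxylated ring B while carbon 4 has a hydrogen neighbour, and because the para carbon 2 is already occupied by bromine. Chemoselectivity follows from the need for a free OH to bind iodine, since ring B is a triether and the CH2 bridges are oxidised by IBX only on heating. Reduction at 0 °C as soon as 4 is consumed should forestall tautomerisation of the 4-alkyl ortho-quinone to a quinone methide.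

Step 4
Reactants: 6 2,4-bis(2-bromo-4,5-dihydroxybenzyl)-1,3,5-trimethoxybenzene
Product: 7 1-bromo-3,5-bis(2,3-dibromo-4,5-dihydroxybenzyl)-2,4,6-trimethoxybenzene
Conditions: Br2 (3.05 equiv, slow addition), AcOH/CH2Cl2, 0 °C to rt
Reagents that add atoms: bromine, BrBr
Why: In this electrophilic aromatic bromination the last open carbon of the trialkoxy ring B should react first, and on each catechol ring carbon 3 is ortho to the carbon-4 hydroxyl with only the carbon-2 bromine beside it, whereas carbon 6 is meta to that deactivating bromine and screened by the CH2 that carries the by then hexasubstituted ring B.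

Step 5
Reactants: 7 1-bromo-3,5-bis(2,3-dibromo-4,5-dihydroxybenzyl)-2,4,6-trimethoxybenzene
Product: 8 vidalol B, 2-bromo-4,6-bis(2,3-dibromo-4,5-dihydroxybenzyl)benzene-1,3,5-triol
Conditions: BBr3 (10 equiv), CH2Cl2, −78 °C to rt; then H2O, 0 °C
Reagents that add atoms: none
Why: Lewis-acid cleavage of aryl methyl ethers with BBr3, in which boron coordinates the ether oxygen and bromide removes the methyl group by SN2 attack, is the standard unveiling of polybrominated phenols and should leave the aryl–Br bonds and the diarylmethane bridges intact at low temperature.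

**Compound list**

1 | 2-bromo-5-hydroxybenzaldehyde | O=Cc1cc(O)ccc1Br | starting material
2 | 4-bromo-3-(hydroxymethyl)phenol (2-bromo-5-hydroxybenzyl alcohol) | OCc1cc(O)ccc1Br | intermediate
3 | 1,3,5-trimethoxybenzene | COc1cc(OC)cc(OC)c1 | starting material
4 | 2,4-bis(2-bromo-5-hydroxybenzyl)-1,3,5-trimethoxybenzene | COc1cc(OC)c(Cc2cc(O)ccc2Br)c(OC)c1Cc1cc(O)ccc1Br | intermediate
5 | 5,5'-[(2,4,6-trimethoxy-1,3-phenylene)bis(methylene)]bis(4-bromocyclohexa-3,5-diene-1,2-dione), the bis(ortho-quinone), not isolated | COc1cc(OC)c(CC2=CC(=O)C(=O)C=C2Br)c(OC)c1CC1=CC(=O)C(=O)C=C1Br | intermediate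
6 | 2,4-bis(2-bromo-4,5-dihydroxybenzyl)-1,3,5-trimethoxybenzene | COc1cc(OC)c(Cc2cc(O)c(O)cc2Br)c(OC)c1Cc1cc(O)c(O)cc1Br | intermediate
7 | 1-bromo-3,5-bis(2,3-dibromo-4,5-dihydroxybenzyl)-2,4,6-trimethoxybenzene | COc1c(Br)c(OC)c(Cc2cc(O)c(O)c(Br)c2Br)c(OC)c1Cc1cc(O)c(O)c(Br)c1Br | intermediate
8 | vidalol B, 2-bromo-4,6-bis(2,3-dibromo-4,5-dihydroxybenzyl)benzene-1,3,5-triol | Oc1cc(Cc2c(O)c(Br)c(O)c(Cc3cc(O)c(O)c(Br)c3Br)c2O)c(Br)c(Br)c1O | target

**Count**

Total step count: 5. Longest linear sequence: 5 steps (1 → 2 → 4 → 6 → 7 → 8); compound 3 enters in step 2.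

**Steps most likely to fail**

Step 3. The para-bromophenol rings carry only an alkyl donor and may bind and reduce IBX too slowly. The alkyl ortho-quinone units may also tautomerise to quinone methides, or add nucleophiles at the bromine-bearing carbon, before they are reduced. The fallback sets out from 4 and replaces the oxidative dearomatisation by a formylation–oxidation sequence. Magnesium-phenoxide-directed ortho-formylation (MgCl2, Et3N, paraformaldehyde, MeCN, reflux) should place a formyl group on the same unhindered carbon 4 of each ring A and give 2,4-bis(2-bromo-4-formyl-5-hydroxybenzyl)-1,3,5-trimethoxybenzene F1. Dakin oxidation of both salicylaldehyde units (aqueous H2O2, NaOH, THF, 0 °C, then dilute HCl) then turns each formyl-bearing carbon into a hydroxyl-bearing one, and the route is rejoined at 6.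

Step 4. Bromination may stray to carbon 6 of ring A in competition with carbon 3, run on to tribrominated rings, displace a benzyl group from ring B by ipso attack, or be diverted into oxidation of the catechols by Br2. The fallback sets out from 6 and fixes the site by acidity instead of by electrophilic preference. Fourfold O-methylation (MeI, K2CO3, acetone, reflux) gives 2,4-bis(2-bromo-4,5-dimethoxybenzyl)-1,3,5-trimethoxybenzene F2. Directed ortho-metalation with LiN(iPr)2 (LDA, THF, −78 °C) should remove the hydrogen at carbon 3 of each ring A, the only one flanked by both a bromine and a methoxy group. Quenching the aryllithium at −78 °C with BrCCl2CCl2Br gives 2,4-bis(2,3-dibromo-4,5-dimethoxybenzyl)-1,3,5-trimethoxybenzene F3. One equivalent of N-bromosuccinimide (MeCN, 0 °C) then brominates the far more electron-rich ring B at its last open carbon to give 1-bromo-3,5-bis(2,3-dibromo-4,5-dimethoxybenzyl)-2,4,6-trimethoxybenzene F4. Cleavage of all seven methyl ethers with BBr3 (CH2Cl2, −78 °C to rt) rejoins the route at 8.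

Step 2. The one-flask double alkylation may give statistical mixtures of mono-, bis- and tris-benzylated ring B, and ionisation of a benzylic alcohol without a cation-stabilising group may be sluggish. The fallback sets out from 2 and 3, changes the electrophile to a halide, and forms the two CH2–ring B bonds one at a time. Aqueous HBr (48 %, 60 °C) converts 2 into 4-bromo-3-(bromomethyl)phenol F5. ZnBr2-catalysed Friedel–Crafts benzylation (10 mol %, CH2Cl2, rt) of a fivefold excess of 3 with this bromide should stop cleanly at 2-(2-bromo-5-hydroxybenzyl)-1,3,5-trimethoxybenzene F6, which is isolated while the excess of 3 is recovered. A second benzylation of the monobenzyl compound with one further equivalent of the bromide under the same catalysis rejoins the route at 4.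

Further compounds
F1 | step 3 | 2,4-bis(2-bromo-4-formyl-5-hydroxybenzyl)-1,3,5-trimethoxybenzene | COc1cc(OC)c(Cc2cc(O)c(C=O)cc2Br)c(OC)c1Cc1cc(O)c(C=O)cc1Br
F2 | step 4 | 2,4-bis(2-bromo-4,5-dimethoxybenzyl)-1,3,5-trimethoxybenzene | COc1cc(OC)c(Cc2cc(OC)c(OC)cc2Br)c(OC)c1Cc1cc(OC)c(OC)cc1Br
F3 | step 4 | 2,4-bis(2,3-dibromo-4,5-dimethoxybenzyl)-1,3,5-trimethoxybenzene | COc1cc(OC)c(Cc2cc(OC)c(OC)c(Br)c2Br)c(OC)c1Cc1cc(OC)c(OC)c(Br)c1Br
F4 | step 4 | 1-bromo-3,5-bis(2,3-dibromo-4,5-dimethoxybenzyl)-2,4,6-trimethoxybenzene | COc1c(Br)c(OC)c(Cc2cc(OC)c(OC)c(Br)c2Br)c(OC)c1Cc1cc(OC)c(OC)c(Br)c1Br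
F5 | step 2 | 4-bromo-3-(bromomethyl)phenol | BrCc1cc(O)ccc1Br
F6 | step 2 | 2-(2-bromo-5-hydroxybenzyl)-1,3,5-trimethoxybenzene | COc1cc(OC)c(Cc2cc(O)ccc2Br)c(OC)c1
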